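The target you want is also the raw material of its isomer, so the selectivity S, the share of target in target plus isomer, starts high and slides.

| flask | substrate | temperature | remark | time |
|---|---|---|---|---|
| north | 0.017 M | 35 °C | run made earlier |  |
| west | 0.039 M | 68 °C | run made earlier |  |
| dawn | 0.026 M | 40 °C |  | 3.0 h |
| winter | 0.026 M | 60 °C |  | 3.0 h |
| summer | 0.026 M | 80 °C |  | 3.0 h |
| noon | 0.026 M | 20 °C |  | 3.0 h |

| run | time / h | target / % | isomer of the product / % | substrate / % |
|---|---|---|---|---|
| north | 0.500 | 0.9 | 0 | 97.3 |
| north | 1.50 | 6.2 | 0.7 | 93.5 |
| north | 3.00 | 9.4 | 0.7 | 88.4 |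
| north | 5.00 | 15.2 | 3.6 | 80.7 |
| north | 6.00 | 15.9 | 4.3 | 78.9 |
| north | 8.00 | 20.9 | 7.4 | 74.7 |
| north | 10.0 | 21.8 | 10.4 | 66.4 |
| west | 0.250 | 18.0 | 16.6 | 66.8 |
| west | 0.333 | 20.9 | 22.4 | 59.6 |
| west | 0.500 | 21.3 | 36.4 | 44.4 |
| west | 0.833 | 19.2 | 55.1 | 28.4 |
| west | 1.33 | 15.7 | 74.0 | 12.3 |
| west | 2.00 | 14.6 | 80.9 | 3.5 |
| west | 3.00 | 13.1 | 87.5 | 0 |

(each reading ± 1 percentage point)

* the flasks by share of target in all that became target or isomer of the product, highest first, at 3.0 h (dawn / winter / summer / noon)
* the same order at 10 min (dawn / winter / summer / noon)
* the share of target in all that became target or isomer of the product of the flask you put first, at 3.0 h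
* the share of target in all that became target or isomer of the product of the flask you put last, at 3.0 h

Watch a flask in slow motion. In the first instants substrate feeds target and the isomer lags: at 1.50 h the north run reads 6.2% target against 0.7% isomer.

In the middle, while substrate falls slowly, target grows in step with time and isomer, fed by target, with the square of time. So the ratio of isomer to target climbs in step with time, at a rate ρ = k/2, where k is the forward rate constant from target to isomer. North's last reading gives 0.0477 h⁻¹ at 35 °C, and west's first gives 3.69 h⁻¹ at 68 °C. Substrate reads 66.4% and 66.8% at those two points, so both values are rough. This ρ is the isomer clock: as long as substrate falls slowly and the way back from isomer to target does not count, ρt is the ratio itself, and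

S = 1/(1 + ρt).

You can carry it between temperatures. Each reading carries a scatter of 1 percentage point, and the two values of ρ together give an activation energy of 115 kJ mol⁻¹. My own reckoning at 3.0 h is then as follows, with the clock stretched past its middle stage for winter:

noon: ρt = 0.0143, S = 98.6%

dawn: ρt = 0.293, S = 77.3%

winter: ρt = 4.17, S = 19.3%

summer: ρt = 44.0

At the end of the west run, target reads 14.6% and then 13.1%, with substrate reading 0%. The ratio from west's last reading stands at 6.68, which I read as an equilibrium ratio: thermodynamic rather than kinetic control. Summer's count is larger than that, so I stop the clock there and, taking that ratio to hold at 80 °C too, give summer the west share, 13.0%. That puts summer last.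

The forecast gives the same order at 3.0 h, noon > dawn > winter > summer, and noon > dawn > winter > summer at 10 min, with 98.5% for noon and 13% for summer. It assumes that “K changes little with temperature”.

The flasks give noon > dawn > summer > winter at 3.0 h and noon > dawn > winter > summer at 10 min, with 98.7% first and 14.6% last.

    substrate → target (k = 0.700 h⁻¹, Ea = 98.0 kJ mol⁻¹)
    target ⇌ isomer of the product (K = 10.0, k = 2.10 h⁻¹, Ea = 112 kJ mol⁻¹, ΔH = −53.0 kJ mol⁻¹)
    (constants at 60 °C)

Dawn, reckoned at 77.3%, stands at 79.0%. My order and the forecast's part from the flasks at the hot end: at 3.0 h summer's 22.8% lies above winter's 14.6%, and winter still holds 12% substrate. Now run winter's charge at 35 °C for 3.0 h. That is north's temperature, and the steps above are first order, so ρ carries over from north's smaller charge and the count is 0.143. This gives S = 87.5%, and that neighbouring flask reads 9.97% target, 1.25% isomer and a share of 88.8%.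

The earlier runs and the new flask come from a simulation for an exercise.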